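**Retrosynthetic overview**

1. Numbering (germacrane): carbocycle C1–C10 with C1 = CHOH, C4 = oxirane C(CH3), C5 = oxirane CH, C6 = lactone O–CH, C8 = CH–O-tigloyl, C10 = CH(CH3); butenolide O–C6–C7=C11(C13H2OAc)–C12(=O).
2. Enabling feature: the oxirane is cis-fused to the ten-membered ring (C3 and C6 on the same side of C4–C5), so it is the oxide of a (4Z)-trisubstituted olefin. Its C5 end sits on the butenolide γ-carbon C6 and its C4 end carries only CH3 and C3, which is a vinyl/isopropenyl pair for ring-closing metathesis; the (8S)-hydroxyl lies over the olefin face that must be oxidised.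
3. Tiglate at C8 and silyl ether at C1 (last) ⇒ oxirane by 8-OH-directed epoxidation ⇒ C4=C5 by RCM of a γ-vinylbutenolide triene ⇒ butenolide by singlet-oxygen opening of a 2-silylfuran and asymmetric Ni/Cr vinylation–lactonisation at C6.
4. ⇒ C7–C8 bond from a C4-lithiated 2-silyl-3-furanmethanol and a trans-β-methyl-γ-lactone (C8–C10, C1–C4), C8 by CBS reduction ⇒ lactone from 4-methylpent-4-enal by anti-crotylboration (C1, C10), hydroboration and oxidative lactonisation.
5. Ring order: γ-lactone (temporary, opened at fragment union) → furan (purchased) → butenolide → ten-membered carbocycle → oxirane.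

Key step: step 13

Remark: the side-chain ester is read as the (E)-2-methylbut-2-enoate (tiglate) as drawn; the CIP descriptor of C6 changes from R (vinyl and olefin stages) to S (oxirane stage) without any change in space.

**Route**

Step 1
Reactants: 1 ethyl 4-methylpent-4-enoate
Product: 2 4-methylpent-4-enal
Conditions: DIBAL-H (1.05 equiv), CH2Cl2, −78 °C; Rochelle salt
Reagents that add atoms: none
Why: DIBAL-H half-reduction of an ester stops at the aldehyde because the aluminium hemiacetal is stable at −78 °C, and the isolated 1,1-disubstituted olefin is inert.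

Step 2
Reactants: 2 4-methylpent-4-enal
Product: 3 (3R,4S)-3,7-dimethylocta-1,7-dien-4-ol
Conditions: (E)-crotylboronic acid pinacol ester (1.2 equiv), (R)-TRIP phosphoric acid (5 mol %), 4 Å MS, toluene, −30 °C
Reagents that add atoms: (E)-crotylboronic acid pinacol ester, C/C=C/CB1OC(C)(C)C(C)(C)O1
Why: Chiral phosphoric acid-catalysed crotylboration runs through a closed chair transition state in which the (E)-crotyl geometry sets the anti C10-methyl/C1-hydroxyl relationship and the (R)-catalyst directs Re-face attack to give the (4S)-carbinol.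

Step 3
Reactants: 3 (3R,4S)-3,7-dimethylocta-1,7-dien-4-ol
Product: 5 (3R,4S)-3,7-dimethyloct-7-ene-1,4-diol, via bis-catecholboron adduct 4 (not isolated)
Conditions: catecholborane (2.5 equiv), RhCl(PPh3)3 (3 mol %), THF, 0 °C to rt; then NaOH, 30% H2O2, 0 °C
Reagents that add atoms: hydrogen peroxide, OO
Why: Rh-catalysed hydroboration discriminates the monosubstituted vinyl group from the 1,1-disubstituted olefin and places boron on the terminal carbon, so oxidation should give the primary alcohol that becomes C8 without touching a stereocentre.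

Step 4
Reactants: 5 (3R,4S)-3,7-dimethyloct-7-ene-1,4-diol
Product: 7 (4R,5S)-4-methyl-5-(3-methylbut-3-en-1-yl)oxolan-2-one, via lactol 6 (not isolated)
Conditions: TEMPO (20 mol %), PhI(OAc)2 (2.5 equiv), CH2Cl2, rt
Reagents that add atoms: none
Why: Oxoammonium oxidation is selective for the primary alcohol, the aldehyde is trapped by the C1 hydroxyl as the lactol and this is oxidised on to the γ-lactone (TEMPO/PhI(OAc)2 oxidative lactonisation of a 1,4-diol), leaving both stereocentres untouched.

Step 5
Reactants: 8 furan-3-ylmethanol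
Product: 9 triethyl(furan-3-ylmethoxy)silane
Conditions: Et3SiCl (1.1 equiv), imidazole, CH2Cl2, 0 °C
Reagents that add atoms: chlorotriethylsilane, CC[Si](Cl)(CC)CC
Why: Standard imidazole-mediated O-silylation of a primary alcohol installs the silicon that is relayed to carbon in the next step.

Step 6
Reactants: 9 triethyl(furan-3-ylmethoxy)silane
Product: 11 [2-(triethylsilyl)furan-3-yl]methanol, via 2-lithiofuran 10 (not isolated)
Conditions: n-BuLi (1.3 equiv), HMPA (1.3 equiv), THF, −78 °C to rt; then H2O
Reagents that add atoms: none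
Why: Lithiation at the α-position next to the substituent followed by 1,4 O→C silyl migration (retro-[1,4]-Brook rearrangement of 3-(silyloxymethyl)furans) puts silicon on the future C12 and frees the alkoxide that directs the next metalation.

Step 7
Reactants: 11 [2-(triethylsilyl)furan-3-yl]methanol; 7 (4R,5S)-4-methyl-5-(3-methylbut-3-en-1-yl)oxolan-2-one
Product: 13 (3R,4S)-4-hydroxy-1-[4-(hydroxymethyl)-5-(triethylsilyl)furan-3-yl]-3,7-dimethyloct-7-en-1-one, via dilithio species 12 (not isolated)
Conditions: 11, n-BuLi (2.2 equiv), DME, 0 °C; then 7 (0.9 equiv), THF, −78 °C; then H2O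
Reagents that add atoms: none
Why: With C2 blocked by silicon the lithium alkoxide directs lithiation to C4 of the furan (directed ortho-metalation), and the aryllithium opens the γ-lactone to a lithium hemiketal that persists at −78 °C, so a single addition should give the C8 ketone and release the C1 hydroxyl.

Step 8
Reactants: 13 (3R,4S)-4-hydroxy-1-[4-(hydroxymethyl)-5-(triethylsilyl)furan-3-yl]-3,7-dimethyloct-7-en-1-one
Product: 14 {4-[(3R,4S)-4-hydroxy-3,7-dimethyloct-7-enoyl]-2-(triethylsilyl)furan-3-yl}methyl acetate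
Conditions: AcCl (1.1 equiv), 2,4,6-collidine, CH2Cl2, −78 °C
Reagents that add atoms: acetyl chloride, CC(Cl)=O
Why: Acetyl chloride/collidine at low temperature acylates the primary furylmethyl alcohol much faster than the hindered secondary C1 hydroxyl (selective primary acetylation), which installs the C13 acetate of the target early.

Step 9
Reactants: 14 {4-[(3R,4S)-4-hydroxy-3,7-dimethyloct-7-enoyl]-2-(triethylsilyl)furan-3-yl}methyl acetate
Product: 15 {4-[(3R,4S)-3,7-dimethyl-4-(triethylsilyloxy)oct-7-enoyl]-2-(triethylsilyl)furan-3-yl}methyl acetate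
Conditions: Et3SiCl (1.5 equiv), imidazole, DMAP (cat.), DMF, rt
Reagents that add atoms: chlorotriethylsilane, CC[Si](Cl)(CC)CC
Why: Silyl ether formation on the open-chain γ-hydroxy ketone masks the C1 hydroxyl so that it cannot compete with the C8 hydroxyl in the directed epoxidation and the esterification.

Step 10
Reactants: 15 {4-[(3R,4S)-3,7-dimethyl-4-(triethylsilyloxy)oct-7-enoyl]-2-(triethylsilyl)furan-3-yl}methyl acetate
Product: 16 {4-[(1S,3R,4S)-1-hydroxy-3,7-dimethyl-4-(triethylsilyloxy)oct-7-en-1-yl]-2-(triethylsilyl)furan-3-yl}methyl acetate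
Conditions: (R)-Me-CBS (0.5 equiv), catecholborane (2 equiv), toluene, −78 to −40 °C
Reagents that add atoms: none
Why: In this Corey–Bakshi–Shibata reduction the furan is the large group of the furyl alkyl ketone, so the (R)-oxazaborolidine should deliver hydride to give the (8S)-carbinol, and catecholborane neither hydroborates the olefin nor reduces the acetate under these conditions.

Step 11
Reactants: 16 {4-[(1S,3R,4S)-1-hydroxy-3,7-dimethyl-4-(triethylsilyloxy)oct-7-en-1-yl]-2-(triethylsilyl)furan-3-yl}methyl acetate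
Product: 18 triethylsilyl (2Z,4S,6R,7S)-2-(acetoxymethyl)-3-formyl-4-hydroxy-6,10-dimethyl-7-(triethylsilyloxy)undeca-2,10-dienoate, via furan endoperoxide 17 (not isolated)
Conditions: O2, visible light, tetraphenylporphyrin (1 mol %), CH2Cl2, −78 °C then 0 °C; concentrated and used crude
Reagents that add atoms: dioxygen, O=O
Why: [4+2] addition of singlet oxygen to the furan followed by migration of silicon from C12 to peroxide oxygen (photooxygenation of 2-silylfurans) opens the ring regiospecifically to the (Z)-4-oxo-2-enoic silyl ester with C12 as carboxyl and C6 as aldehyde, while the isolated 1,1-disubstituted olefin reacts far more slowly with singlet oxygen than the furan.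

Step 12
Reactants: 18 triethylsilyl (2Z,4S,6R,7S)-2-(acetoxymethyl)-3-formyl-4-hydroxy-6,10-dimethyl-7-(triethylsilyloxy)undeca-2,10-dienoate
Product: 20 {(5R)-4-[(1S,3R,4S)-1-hydroxy-3,7-dimethyl-4-(triethylsilyloxy)oct-7-en-1-yl]-2-oxo-5-vinyl-2,5-dihydrofuran-3-yl}methyl acetate, via chromium alkoxide 19 (not isolated)
Conditions: iodoethene (3 equiv), CrCl2 (4 equiv), NiCl2 (2 mol %), chiral oxazoline–sulfonamide ligand (4.4 equiv, antipode chosen for the (6R)-carbinol), Et3N, THF/MeCN, rt; aqueous serine work-up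
Reagents that add atoms: iodoethene, C=CI
Why: Nozaki–Hiyama–Kishi vinylation is selective for the aldehyde beside the silyl and acetate esters, the ligand on chromium controls the face of addition at C6 (the C8 centre is insulated by the sp2 carbon C7), and the C6 alkoxide, held cis to the silyl ester by the C7=C11 geometry, closes the butenolide (5-exo-trig acyl substitution) with loss of silanolate.

Step 13
Reactants: 20 {(5R)-4-[(1S,3R,4S)-1-hydroxy-3,7-dimethyl-4-(triethylsilyloxy)oct-7-en-1-yl]-2-oxo-5-vinyl-2,5-dihydrofuran-3-yl}methyl acetate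
Product: 21 (1S,4Z,6R,8S,10R)-13-acetoxy-8-hydroxy-1-(triethylsilyloxy)germacra-4,7(11)-dien-12,6-olide
Conditions: Hoveyda–Grubbs II (15 mol %, in portions), 1,4-benzoquinone (30 mol %), toluene (1 mM), 90 °C, argon sparge
Reagents that add atoms: none
Why: Ring-closing olefin metathesis: the catalyst forms the ruthenium alkylidene at the monosubstituted C5 vinyl group, which undergoes intramolecular [2+2] cycloaddition with the 1,1-disubstituted C4 isopropenyl group and cycloreversion, forming C4=C5 and releasing ethene. The closest known reaction type is RCM of a monosubstituted/1,1-disubstituted diene to a (Z)-trisubstituted olefin in nine- and ten-membered carbocycles that carry a butenolide. The ten-membered carbocycle is closed as a medium-ring metathesis giving an endocyclic olefin, with the butenolide remaining as the fused ring. No stereocentre is formed; the Z geometry that the cis-fused oxirane requires should be imposed by ring strain (the E-trisubstituted olefin in this butenolide-fused cyclodecene is much higher in energy) and by the reversibility of metathesis, and C1, C6, C8 and C10 are not touched. The step needs ring closure over oligomerisation and no olefin migration; high dilution, the slow homodimerisation of both hindered olefins and benzoquinone (which suppresses Ru–H isomerisation of the γ-vinylbutenolide) should secure this, and the tetrasubstituted butenolide olefin is inert to the catalyst.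

Step 14
Reactants: 21 (1S,4Z,6R,8S,10R)-13-acetoxy-8-hydroxy-1-(triethylsilyloxy)germacra-4,7(11)-dien-12,6-olide
Product: 22 (1S,4R,5S,6S,8S,10R)-13-acetoxy-4,5-epoxy-8-hydroxy-1-(triethylsilyloxy)germacr-7(11)-en-12,6-olide
Conditions: VO(acac)2 (10 mol %), t-BuOOH (1.5 equiv, in decane), CH2Cl2, 0 °C to rt
Reagents that add atoms: tert-butyl hydroperoxide, CC(C)(C)OO
Why: In this hydroxyl-directed vanadium-catalysed epoxidation the vanadate ester of the (8S)-alcohol, which sits on the C7 side of the ring directly over one face of the C4=C5 olefin, should deliver the peroxide oxygen to that face and set C4 (R) and C5 (S) together by syn addition to the Z-olefin, while the electron-poor tetrasubstituted butenolide olefin is not epoxidised.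

Step 15
Reactants: 22 (1S,4R,5S,6S,8S,10R)-13-acetoxy-4,5-epoxy-8-hydroxy-1-(triethylsilyloxy)germacr-7(11)-en-12,6-olide
Product: 23 (1S,4R,5S,6S,8S,10R)-13-acetoxy-4,5-epoxy-8-[(E)-2-methylbut-2-enoyloxy]-1-(triethylsilyloxy)germacr-7(11)-en-12,6-olide
Conditions: tiglic acid (3 equiv), 2,4,6-trichlorobenzoyl chloride, Et3N, toluene, rt; then 22, DMAP, rt to 40 °C
Reagents that add atoms: tiglic acid, C/C=C(\C)C(=O)O
Why: Yamaguchi esterification acylates the only free hydroxyl with retention at C8 and avoids the vinylketene pathway that deconjugates enoyl chlorides, and the oxirane, lying on the same face as O8, cannot be opened from the back by that oxygen.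

Step 16
Reactants: 23 (1S,4R,5S,6S,8S,10R)-13-acetoxy-4,5-epoxy-8-[(E)-2-methylbut-2-enoyloxy]-1-(triethylsilyloxy)germacr-7(11)-en-12,6-olide
Product: 24 (1S,4R,5S,6S,8S,10R)-13-acetoxy-4,5-epoxy-1-hydroxy-8-[(E)-2-methylbut-2-enoyloxy]germacr-7(11)-en-12,6-olide (CNP0159184.1)
Conditions: HF·pyridine, pyridine, THF, 0 °C
Reagents that add atoms: none
Why: Pyridine-buffered fluoride cleaves the secondary triethylsilyl ether (Si–F bond formation) under conditions too weakly acidic to trigger transannular opening of the oxirane by the liberated C1 hydroxyl, and leaves tiglate, acetate and butenolide untouched.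

**Compound list**

1 | ethyl 4-methylpent-4-enoate | CCOC(=O)CCC(C)=C | starting material
2 | 4-methylpent-4-enal | O=CCCC(C)=C | intermediate
3 | (3R,4S)-3,7-dimethylocta-1,7-dien-4-ol | C=C[C@@H](C)[C@@H](O)CCC(C)=C | intermediate
4 | bis-catecholboron adduct of 3 (C-boronate at the terminal carbon, O-borate at the carbinol) | c1ccc2OB(CC[C@@H](C)[C@@H](OB3Oc4ccccc4O3)CCC(C)=C)Oc2c1 | intermediate (not isolated)
5 | (3R,4S)-3,7-dimethyloct-7-ene-1,4-diol | OCC[C@@H](C)[C@@H](O)CCC(C)=C | intermediate
6 | (4R,5S)-4-methyl-5-(3-methylbut-3-en-1-yl)oxolan-2-ol (lactol, both anomers) | OC1C[C@@H](C)[C@H](CCC(C)=C)O1 | intermediate (not isolated)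
7 | (4R,5S)-4-methyl-5-(3-methylbut-3-en-1-yl)oxolan-2-one | O=C1C[C@@H](C)[C@H](CCC(C)=C)O1 | intermediate
8 | furan-3-ylmethanol | OCc1ccoc1 | starting material
9 | triethyl(furan-3-ylmethoxy)silane | CC[Si](CC)(CC)OCc1ccoc1 | intermediate
10 | {3-[(triethylsilyloxy)methyl]furan-2-yl}lithium | CC[Si](CC)(CC)OCc1ccoc1[Li] | intermediate (not isolated)
11 | [2-(triethylsilyl)furan-3-yl]methanol | CC[Si](CC)(CC)c1occc1CO | intermediate
12 | lithium [4-lithio-2-(triethylsilyl)furan-3-yl]methoxide | [Li]OCc1c([Si](CC)(CC)CC)occ1[Li] | intermediate (not isolated)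
13 | (3R,4S)-4-hydroxy-1-[4-(hydroxymethyl)-5-(triethylsilyl)furan-3-yl]-3,7-dimethyloct-7-en-1-one | O=C(C[C@@H](C)[C@@H](O)CCC(C)=C)c1coc([Si](CC)(CC)CC)c1CO | intermediate
14 | {4-[(3R,4S)-4-hydroxy-3,7-dimethyloct-7-enoyl]-2-(triethylsilyl)furan-3-yl}methyl acetate | O=C(C[C@@H](C)[C@@H](O)CCC(C)=C)c1coc([Si](CC)(CC)CC)c1COC(C)=O | intermediate
15 | {4-[(3R,4S)-3,7-dimethyl-4-(triethylsilyloxy)oct-7-enoyl]-2-(triethylsilyl)furan-3-yl}methyl acetate | O=C(C[C@@H](C)[C@@H](O[Si](CC)(CC)CC)CCC(C)=C)c1coc([Si](CC)(CC)CC)c1COC(C)=O | intermediate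
16 | {4-[(1S,3R,4S)-1-hydroxy-3,7-dimethyl-4-(triethylsilyloxy)oct-7-en-1-yl]-2-(triethylsilyl)furan-3-yl}methyl acetate | O[C@@H](C[C@@H](C)[C@@H](O[Si](CC)(CC)CC)CCC(C)=C)c1coc([Si](CC)(CC)CC)c1COC(C)=O | intermediate
17 | 2,5-endoperoxide of furan 16 (2,3,7-trioxabicyclo[2.2.1]hept-5-ene, silicon on the C12 bridgehead, both faces) | CC[Si](CC)(CC)C12OOC(O1)C([C@@H](O)C[C@@H](C)[C@@H](O[Si](CC)(CC)CC)CCC(C)=C)=C2COC(C)=O | intermediate (not isolated)
18 | triethylsilyl (2Z,4S,6R,7S)-2-(acetoxymethyl)-3-formyl-4-hydroxy-6,10-dimethyl-7-(triethylsilyloxy)undeca-2,10-dienoate | O=C/C(=C(/COC(C)=O)C(=O)O[Si](CC)(CC)CC)[C@@H](O)C[C@@H](C)[C@@H](O[Si](CC)(CC)CC)CCC(C)=C | intermediate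
19 | chromium(III) alkoxide of triethylsilyl (2Z,4S,6R,7S)-2-(acetoxymethyl)-4-hydroxy-3-[(1R)-1-hydroxyprop-2-en-1-yl]-6,10-dimethyl-7-(triethylsilyloxy)undeca-2,10-dienoate (drawn as the alkoxide) | C=C[C@@H]([O-])/C(=C(/COC(C)=O)C(=O)O[Si](CC)(CC)CC)[C@@H](O)C[C@@H](C)[C@@H](O[Si](CC)(CC)CC)CCC(C)=C | intermediate (not isolated)
20 | {(5R)-4-[(1S,3R,4S)-1-hydroxy-3,7-dimethyl-4-(triethylsilyloxy)oct-7-en-1-yl]-2-oxo-5-vinyl-2,5-dihydrofuran-3-yl}methyl acetate | C=C[C@H]1OC(=O)C(COC(C)=O)=C1[C@@H](O)C[C@@H](C)[C@@H](O[Si](CC)(CC)CC)CCC(C)=C | intermediate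
21 | (1S,4Z,6R,8S,10R)-13-acetoxy-8-hydroxy-1-(triethylsilyloxy)germacra-4,7(11)-dien-12,6-olide | O[C@H]1C[C@@H](C)[C@@H](O[Si](CC)(CC)CC)CC/C(C)=C\[C@H]2OC(=O)C(COC(C)=O)=C12 | intermediate
22 | (1S,4R,5S,6S,8S,10R)-13-acetoxy-4,5-epoxy-8-hydroxy-1-(triethylsilyloxy)germacr-7(11)-en-12,6-olide | O[C@H]1C[C@@H](C)[C@@H](O[Si](CC)(CC)CC)CC[C@@]2(C)O[C@H]2[C@H]2OC(=O)C(COC(C)=O)=C12 | intermediate
23 | (1S,4R,5S,6S,8S,10R)-13-acetoxy-4,5-epoxy-8-[(E)-2-methylbut-2-enoyloxy]-1-(triethylsilyloxy)germacr-7(11)-en-12,6-olide | C/C=C(\C)C(=O)O[C@H]1C[C@@H](C)[C@@H](O[Si](CC)(CC)CC)CC[C@@]2(C)O[C@H]2[C@H]2OC(=O)C(COC(C)=O)=C12 | intermediate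
24 | (1S,4R,5S,6S,8S,10R)-13-acetoxy-4,5-epoxy-1-hydroxy-8-[(E)-2-methylbut-2-enoyloxy]germacr-7(11)-en-12,6-olide (CNP0159184.1) | C/C=C(\C)C(=O)O[C@H]1C[C@@H](C)[C@@H](O)CC[C@@]2(C)O[C@H]2[C@H]2OC(=O)C(COC(C)=O)=C12 | target

**Totals and risks**

Total step count: 16. Longest linear sequence: 14 steps (steps 1–4, then 7–16 from compound 1).

The three steps most likely to fail:

Step 13 (ring closure). The ruthenium alkylidene may not form on the hindered C5 vinyl group, or may cross-couple between molecules instead of closing the strained ten-membered ring. The fallback moves the catalyst loading site and makes formation of the C5 alkylidene intramolecular and irreversible. It sets out from 18: the Ni/Cr coupling of step 12 is run with (E)-3-(allyloxy)-1-iodoprop-1-ene (from (E)-3-iodoprop-2-en-1-ol and allyl bromide) in place of iodoethene and should give the relay triene {(5R)-5-[(E)-3-(allyloxy)prop-1-en-1-yl]-4-[(1S,3R,4S)-1-hydroxy-3,7-dimethyl-4-(triethylsilyloxy)oct-7-en-1-yl]-2-oxo-2,5-dihydrofuran-3-yl}methyl acetate F1. With a second-generation ruthenium catalyst in dilute toluene at 80 °C the catalyst should load on the unhindered allyl ether, expel 2,5-dihydrofuran and so generate the C5 alkylidene next to the butenolide, which can only close on the C4 isopropenyl group (relay ring-closing metathesis). The sequence comes back to the route at 21.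

Step 12 (vinylation at C6). Facial selectivity at the aldehyde may be poor because of a mismatch between ligand and substrate, and Cr(II) may reduce the electron-poor oxo-enoate by single-electron transfer. The fallback replaces the chromium reagent by a zinc acetylide and adds the two olefinic hydrogens later. It sets out from 18: Zn–ProPhenol-catalysed addition of (trimethylsilyl)acetylene (Me2Zn, toluene), a reaction class that works well on α,β-unsaturated aldehydes, followed by the same lactonisation should give {(5S)-4-[(1S,3R,4S)-1-hydroxy-3,7-dimethyl-4-(triethylsilyloxy)oct-7-en-1-yl]-2-oxo-5-[(trimethylsilyl)ethynyl]-2,5-dihydrofuran-3-yl}methyl acetate F2. Silver nitrate-catalysed protodesilylation in aqueous acetone should give the terminal alkyne {(5R)-5-ethynyl-4-[(1S,3R,4S)-1-hydroxy-3,7-dimethyl-4-(triethylsilyloxy)oct-7-en-1-yl]-2-oxo-2,5-dihydrofuran-3-yl}methyl acetate F3, and Lindlar semi-hydrogenation (H2, Pd/CaCO3/Pb, quinoline), which spares the 1,1-disubstituted olefin, should give 20, where the route is rejoined.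

Step 14 (epoxidation). Delivery from the bishomoallylic hydroxyl may be too slow or too loosely organised, so that the oxidant attacks the more exposed olefin face and gives the epimeric oxirane. The fallback uses the exposed face on purpose and inverts the outcome through a halohydrin. It sets out from 21: esterification under the conditions of step 15 should give the olefin tiglate (1S,4Z,6R,8S,10R)-13-acetoxy-8-[(E)-2-methylbut-2-enoyloxy]-1-(triethylsilyloxy)germacra-4,7(11)-dien-12,6-olide F4. NBS in aqueous DME at 0 °C should form the bromonium ion on the face away from the C8 ester, and water should open it at the tertiary C4 from the opposite face to give the bromohydrin (1S,4R,5R,6S,8S,10R)-13-acetoxy-5-bromo-4-hydroxy-8-[(E)-2-methylbut-2-enoyloxy]-1-(triethylsilyloxy)germacr-7(11)-en-12,6-olide F5. DBU in CH2Cl2 then closes the oxirane with inversion at C5, which places the oxygen on the face that a direct electrophile avoids, and the sequence returns to the route at 23.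

**Further compounds**

F1 | step 13 | {(5R)-5-[(E)-3-(allyloxy)prop-1-en-1-yl]-4-[(1S,3R,4S)-1-hydroxy-3,7-dimethyl-4-(triethylsilyloxy)oct-7-en-1-yl]-2-oxo-2,5-dihydrofuran-3-yl}methyl acetate | C=CCOC/C=C/[C@H]1OC(=O)C(COC(C)=O)=C1[C@@H](O)C[C@@H](C)[C@@H](O[Si](CC)(CC)CC)CCC(C)=C
F2 | step 12 | {(5S)-4-[(1S,3R,4S)-1-hydroxy-3,7-dimethyl-4-(triethylsilyloxy)oct-7-en-1-yl]-2-oxo-5-[(trimethylsilyl)ethynyl]-2,5-dihydrofuran-3-yl}methyl acetate | C[Si](C)(C)C#C[C@H]1OC(=O)C(COC(C)=O)=C1[C@@H](O)C[C@@H](C)[C@@H](O[Si](CC)(CC)CC)CCC(C)=C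
F3 | step 12 | {(5R)-5-ethynyl-4-[(1S,3R,4S)-1-hydroxy-3,7-dimethyl-4-(triethylsilyloxy)oct-7-en-1-yl]-2-oxo-2,5-dihydrofuran-3-yl}methyl acetate | C#C[C@H]1OC(=O)C(COC(C)=O)=C1[C@@H](O)C[C@@H](C)[C@@H](O[Si](CC)(CC)CC)CCC(C)=C
F4 | step 14 | (1S,4Z,6R,8S,10R)-13-acetoxy-8-[(E)-2-methylbut-2-enoyloxy]-1-(triethylsilyloxy)germacra-4,7(11)-dien-12,6-olide | C/C=C(\C)C(=O)O[C@H]1C[C@@H](C)[C@@H](O[Si](CC)(CC)CC)CC/C(C)=C\[C@H]2OC(=O)C(COC(C)=O)=C12
F5 | step 14 | (1S,4R,5R,6S,8S,10R)-13-acetoxy-5-bromo-4-hydroxy-8-[(E)-2-methylbut-2-enoyloxy]-1-(triethylsilyloxy)germacr-7(11)-en-12,6-olide | C/C=C(\C)C(=O)O[C@H]1C[C@@H](C)[C@@H](O[Si](CC)(CC)CC)CC[C@@](C)(O)[C@H](Br)[C@H]2OC(=O)C(COC(C)=O)=C12
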